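## The problem

Locants: the cyclobutane is C1–C5–C6–C10, ring A is C1–C2–C3–C4–C5, ring C is C6–C7–C8–C9–C10, and the butenolide is C6–O–C12(=O)–C11=C7. C13, C14 and C15 are the carbons on C11, C10 and C4; β is the cyclobutane face that carries C14, and α is the other face.

Target 38 is a linear 5-4-5 carbotricycle. Both cyclopentanes hang from the α side of the four-membered ring (cis-syn-cis), and a butenolide is fused to ring C through C6–C7. There are seven stereocentres (C1, C2, C4, C5, C6, C8, C10). H1, H5, the lactone oxygen on C6, C14 and the oxygens on C2, C4 and C8 all lie on the β face, and C6 and C10 are neighbouring, fully substituted carbons of the strained ring.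

Once C6 and C10 are fixed, the fold of the skeleton leaves β as the open face, so C1, C5 and C8 can be derived from them. C2 and C4 sit on the outer edge of ring A and must be set independently, or serve as the source of chirality.

The fragile points are these:
- A C4 ketone beside a free C6 hydroxyl invites retro-aldol cleavage of the cyclobutane.
- A radical or cation at C4 or C7 is a cyclobutylcarbinyl ring-opening trigger.
- A C6-hydroxy C7-ketone can undergo an α-ketol shift to a norbornanone.
- The allylic C13 acetate is expelled from the dienolate formed by deprotonation at C8.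
- Three different esters stand beside a free tertiary alcohol.

The enabling feature is that deleting C6–C10 merges the four-membered ring and ring C into one seven-membered ring, C5–C6–C7–C8–C9–C10–C1. That ring bears oxygen on C6 and a carbonyl-level carbon at C7. It is a 2-alkoxytropone fused to ring A, a class known to close exactly this bond under light.

## Retrosynthesis

**38 from 37.** The cuts are the two acetyl–oxygen bonds and, at C2, the C2–O bond itself. Triol 37 carries its C2 hydroxyl on the α face. One Mitsunobu esterification should convert the primary allylic C13 alcohol and, with inversion, the C2 alcohol, while the tertiary C4 alcohol stays inert. Carrying a β oxygen at C2 from the start is rejected, because that oxygen steers the key step and must be α there. The forward reaction must achieve SN2 displacement with the nucleophile arriving from the open β face.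

**37 from 36, 36 from 35, 35 from 30 and 34.** The cuts are C7=C11 and O6–C12.
- Adding a carbon nucleophile to C7 and lactonising later would pass through a tertiary C7 carbinol beside the cyclobutane.
- Adding C13 to a finished butenolide fails, because C7 is fully substituted and allylic oxidation cannot tell C13 from C8.

C11, C12 and C13 therefore arrive together in phosphono acid 34, three steps from 31. The precursor 30 is a plain α-ketol. The forward steps ask for acylation of a tertiary alcohol and an intramolecular Horner–Wadsworth–Emmons closure.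

**30 from 28 and 29, 28 from 25 through 26.** The cut is C8–O. C6 is quaternary, so the C7 ketone can enolise only towards C8. The α face lies inside the fold, so an electrophilic oxidant must come from β. The tiglate goes on at once, because the secondary C8 hydroxyl must be capped before C6 is acylated, and every later step tolerates it.

**25 from 24, 24 from 23.** The cuts are C1–H and C5–H, plus the benzyl group. Adding hydrogen to the β face of the C1=C5 cyclobutene turns ring A towards ring C. The freed C6 hydroxyl delivers the catalyst to that face, and the α silyloxy group at C2 blocks the other.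

**23 from 22 (key step).** The cut is C6–C10. No neighbouring bond of the cyclobutane offers as much. This cut removes the four-membered ring, ring C and both quaternary centres at once, and it leaves a flat, conjugated bicycle with only the two ring-A stereocentres. The forward reaction must choose the right diene (C6=C5–C1=C10) and the right face.

**22 from 19 through 20 and 21.** Taking C9 out of the tropone (cuts C8–C9 and C9–C10) leaves a benzene ring with adjacent oxygens on C6 and C7. O-alkylating a free tropolone would favour the less hindered C7 oxygen, and a carbene ring expansion of the arene has no regiocontrol. Instead phenol 19 is dearomatised to the symmetric acetal 20, cyclopropanated at C8=C10 to 21, and opened by acid. The carbonyl then stays on C7 and the ether on C6 by construction.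

**19 from 16, 16 from 15, 15 from 14, 14 from 13.** The cuts are C7–O, C4–O and C4=C15. The aryl bromide serves as a masked phenol and needs no protecting group. The C4 carbinol is completed on the flat indane, where a benzylic radical is harmless and the α silyloxy group at C2 directs oxygen to the β face. Building it after the key step would require a C4 ketone, radical or cation next to the cyclobutane, and would have to force C15 into the fold beside the butenolide.

**13 from 12, 12 from 10, 10 from 8.** The cut is C2–O. Benzylic oxidation would compete with the aryl methyl group and the benzyl ether. The ring ketone is used instead: dehydrogenation to indenone 10 followed by enantioselective conjugate borylation puts oxygen on C2 and creates the first stereocentre.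

**8 from 6 and 7, 6 from 5, 5 from 1 and 2.** The cuts are the benzyl ether, C7–Br and ring A. A Fries shift followed by Friedel–Crafts closure places the ketone (C4) next to the phenolic oxygen (C6) and the methyl group (C14) next to C1. The only activated free position then takes bromine. Compound 5 is also an article of commerce.

## Roads not taken

**Alternative 1:** The cut is C9–C10, the last bond of ring C. In the forward direction Rh2(OAc)4 turns diazoketone A1, whose C7–C8–C9 chain hangs from the α side of C6, into a carbenoid. This inserts into the α C10–H bond and gives ketone A2.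

*Merits.* Five-ring C–H insertion is dependable and proceeds with retention, so quaternary C10 forms stereospecifically. A2 already holds C2 and C4 in their final configuration. No inversion at C2 is needed, which is better than the chosen plan.

*Weak points.*
- All the difficulty moves into A1, a cyclobutane with five stereocentres and a tertiary C6 carbinol, and the key step does nothing to build it.
- Cyclobutane C–H bonds are poor donors.
- The C6 silyl ether oxygen can intercept the carbenoid as an oxonium ylide.
- A2 has its ketone at C8 and its carbinol at C7, the reverse of what the butenolide needs.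

*Comparison.* The chosen plan offers one photochemical step that makes the cyclobutane, ring C and both quaternary carbons from a flat precursor. It pays for this with a late Mitsunobu inversion.

**Alternative 2:** The cuts are C6–C7, C11–C12 and C12–O. The forward step is a carbonylative [2+2+1] of the cyclobutanone carbonyl and the tethered alkyne of A3, at Cp2Ti(PMe3)2 or Mo(CO)6. It gives the fully protected tetracycle A4.

*Merits.* Three bonds and two rings form in one step. The tether from C10 forces C7 onto the α face of C6. A4 is only deprotections and acylations away from the target, so in convergence and endgame length this road is clearly superior.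

*Weak points.*
- The hetero variant is established mainly for unstrained aldehydes and aryl ketones, often with stoichiometric titanium.
- This carbonyl is flanked by a quaternary and a tertiary carbon.
- Cyclobutanones are prone to C–C insertion and decarbonylation at low-valent metals.
- Both propargylic positions of A3 carry leaving groups.
- A3 still requires a stereocontrolled cyclobutanone synthesis.

*Comparison.* The chosen plan offers a key reaction with direct precedent on its own substrate class and no metal at the strained stage. It accepts a longer sequence after it.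

**Alternative 3:** The cut is C1–C5. Photolysis of the bicyclo[3.3.0]octane diazoketone A5 triggers a Wolff shift of C5 from C2 to C1. The C4 hydroxyl traps the ketene, giving cyclobutane lactone A6.

*Merits.* The diquinane is readily made by a Pauson–Khand reaction. Wolff contraction is among the most reliable routes to cyclobutanes. The lactone capture fixes C1 cis. As a single reaction it is at least as safe as the tropone closure, and it uses the same equipment.

*Weak points.*
- In A6, ring A exists only as a lactone: C2 is a carboxyl carbon and C3 is absent.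
- C4 is only a secondary carbinol carbon.
- The carbocycle must therefore be rebuilt, and a tertiary alcohol installed next to the cyclobutane, which is the operation this target tolerates worst.

*Comparison.* The chosen plan takes more risk in its key step, but its product contains every skeletal carbon except C11–C13, with C2 and C4 already set.

Key step: step 15

Assumption: centres that are erased again need no control. C8 and C10 of 21 are drawn for ylide attack anti to the C2 silyloxy group, and the phosphonate-bearing carbon of 32–35 is racemic or epimeric and left undefined.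

Step 1
Reactants: 1 4-methylphenol; 2 3-chloropropanoyl chloride
Product: 3 4-methylphenyl 3-chloropropanoate
Conditions: neat, 100 °C
Reagents that add atoms: none
Why: O-acylation of a phenol by an acid chloride; omitting amine base avoids dehydrochlorination of 2.

Step 2
Reactants: 3 4-methylphenyl 3-chloropropanoate
Product: 5 7-hydroxy-4-methylindan-1-one, via Fries ketone 4 (not isolated)
Conditions: AlCl3 (3.5 equiv), neat, 170 °C; then aq. HCl
Reagents that add atoms: none
Why: Fries rearrangement moves the acyl group to the free ortho position, then intramolecular Friedel–Crafts alkylation closes ring A at the only open position beside it, next to the methyl group.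

Step 3
Reactants: 5 7-hydroxy-4-methylindan-1-one
Product: 6 6-bromo-7-hydroxy-4-methylindan-1-one
Conditions: NBS, iPr2NH (cat.), CH2Cl2, 0 °C
Reagents that add atoms: N-bromosuccinimide, O=C1CCC(=O)N1Br
Why: Electrophilic bromination of a phenol; the para position carries the methyl group, so only the free ortho carbon (future C7) is activated.

Step 4
Reactants: 6 6-bromo-7-hydroxy-4-methylindan-1-one; 7 benzyl bromide
Product: 8 7-(benzyloxy)-6-bromo-4-methylindan-1-one
Conditions: K2CO3, DMF, 60 °C
Reagents that add atoms: none
Why: Williamson etherification; it places the benzyl group on the future C6 oxygen before a second oxygen exists, so no catechol has to be differentiated.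

Step 5
Reactants: 8 7-(benzyloxy)-6-bromo-4-methylindan-1-one
Product: 10 7-(benzyloxy)-6-bromo-4-methyl-1H-inden-1-one, via lithium enolate 9 (not isolated)
Conditions: LDA, THF, −78 °C; then PhS(Cl)=NtBu, −78 °C
Reagents that add atoms: none
Why: Mukaiyama dehydrogenation: the enolate attacks sulfur and the adduct loses the sulfenamide by syn elimination at low temperature. No radical or oxidising conditions touch the aryl methyl or the benzylic CH2.

Step 6
Reactants: 10 7-(benzyloxy)-6-bromo-4-methyl-1H-inden-1-one
Product: 12 (3R)-7-(benzyloxy)-6-bromo-3-hydroxy-4-methylindan-1-one, via pinacol boronate 11 (not isolated)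
Conditions: CuCl, NaOtBu, QuinoxP* (cat., enantiomer giving 3R), B2pin2, MeOH, THF, 0 °C; then NaBO3·4H2O, THF/H2O, rt
Reagents that add atoms: bis(pinacolato)diboron, CC1(C)OB(OC1(C)C)B1OC(C)(C)C(C)(C)O1; sodium perborate, [Na+].[O-]OB=O
Why: Copper-catalysed enantioselective conjugate borylation of a cyclic enone. The chiral bisphosphine selects the enone face and sets C2, and perborate oxidation replaces boron by oxygen with retention.

Step 7
Reactants: 12 (3R)-7-(benzyloxy)-6-bromo-3-hydroxy-4-methylindan-1-one
Product: 13 (3R)-7-(benzyloxy)-6-bromo-3-[(tert-butyldimethylsilyl)oxy]-4-methylindan-1-one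
Conditions: TBSCl, imidazole, DMF, rt
Reagents that add atoms: tert-butyldimethylsilyl chloride, CC(C)(C)[Si](C)(C)Cl
Why: Standard silylation under weakly basic conditions that do not dehydrate the β-hydroxy ketone; the group becomes the steering element for steps 9 and 15.

Step 8
Reactants: 13 (3R)-7-(benzyloxy)-6-bromo-3-[(tert-butyldimethylsilyl)oxy]-4-methylindan-1-one
Product: 14 (3R)-7-(benzyloxy)-6-bromo-3-[(tert-butyldimethylsilyl)oxy]-4-methyl-1-methyleneindane
Conditions: Cp2TiMe2, toluene, 70 °C
Reagents that add atoms: dimethyltitanocene, [CH3-].[CH3-].[Ti+4].c1cc[cH-]c1.c1cc[cH-]c1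
Why: Petasis methylenation is non-basic, so the β-silyloxy ketone cannot eliminate. Drift of the double bond into the ring would be harmless, because step 9 passes through the same C4 radical.

Step 9
Reactants: 14 (3R)-7-(benzyloxy)-6-bromo-3-[(tert-butyldimethylsilyl)oxy]-4-methyl-1-methyleneindane
Product: 15 (1R,3R)-7-(benzyloxy)-6-bromo-3-[(tert-butyldimethylsilyl)oxy]-1,4-dimethylindan-1-ol
Conditions: Co(acac)2 (cat.), PhSiH3, O2 (1 atm), THF, 0 °C to rt
Reagents that add atoms: dioxygen, O=O
Why: Mukaiyama hydration: hydrogen-atom transfer to the CH2 gives the planar tertiary benzylic C4 radical. The peri methyl holds the C2 silyloxy group pseudoaxial on the α face, so oxygen should be captured on β and set C4. A C4 radical is safe here because no cyclobutane exists yet.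

Step 10
Reactants: 15 (1R,3R)-7-(benzyloxy)-6-bromo-3-[(tert-butyldimethylsilyl)oxy]-1,4-dimethylindan-1-ol
Product: 16 triethylsilyl ether of 15
Conditions: TESOTf, 2,6-lutidine, CH2Cl2, −78 to 0 °C
Reagents that add atoms: triethylsilyl triflate, CC[Si](CC)(CC)OS(=O)(=O)C(F)(F)F
Why: Silyl triflate with a hindered base is the standard method for tertiary alcohols. The small TES group masks C4–OH during the later acylation of C6–OH and can be removed beside the TBS ether.

Step 11
Reactants: 16 triethylsilyl ether of 15
Product: 19 (1R,3R)-4-(benzyloxy)-1-[(tert-butyldimethylsilyl)oxy]-3,7-dimethyl-3-[(triethylsilyl)oxy]indan-5-ol, via aryllithium 17 (not isolated), via dimethyl boronate 18 (not isolated)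
Conditions: n-BuLi, THF, −78 °C; B(OMe)3, −78 °C to rt; then H2O2, aq. NaOH, 0 °C
Reagents that add atoms: n-butyllithium, [Li]CCCC; trimethyl borate, COB(OC)OC; hydrogen peroxide, OO
Why: Bromine–lithium exchange, borylation and oxidation is a routine one-pot route from aryl bromide to phenol. The oxidation is kept cold and short so that the phenoxide does not expel the para-benzylic silyloxy group.

Step 12
Reactants: 19 (1R,3R)-4-(benzyloxy)-1-[(tert-butyldimethylsilyl)oxy]-3,7-dimethyl-3-[(triethylsilyl)oxy]indan-5-ol
Product: 20 (1R,3R)-7,7-bis(benzyloxy)-3-[(tert-butyldimethylsilyl)oxy]-1,4-dimethyl-1-[(triethylsilyl)oxy]-1,2,3,7-tetrahydro-6H-inden-6-one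
Conditions: PhI(OAc)2, BnOH (10 equiv), CH2Cl2, 0 °C
Reagents that add atoms: benzyl alcohol, OCc1ccccc1
Why: Oxidative dearomatisation of a 2-alkoxyphenol to a masked o-benzoquinone; the alcohol adds at the alkoxy-bearing carbon, where the phenoxenium charge is best stabilised. Two identical acetal arms guarantee that loss of either one leaves a benzyl ether.

Step 13
Reactants: 20 (1R,3R)-7,7-bis(benzyloxy)-3-[(tert-butyldimethylsilyl)oxy]-1,4-dimethyl-1-[(triethylsilyl)oxy]-1,2,3,7-tetrahydro-6H-inden-6-one
Product: 21 cyclopropane adduct of 20 across C8=C10 (C9 methylene on the β face)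
Conditions: Me3S(O)I, NaH, DMSO/THF, rt
Reagents that add atoms: trimethylsulfoxonium iodide, C[S+](C)(C)=O.[I-]
Why: Corey–Chaykovsky cyclopropanation, known for masked o-benzoquinones. Carbonyl addition of the sulfoxonium ylide is reversible, the δ carbon C5 is buried, and 1,4-addition at C10 followed by closure onto C8 inserts C9.

Step 14
Reactants: 21 cyclopropane adduct of 20 across C8=C10
Product: 22 (1R,3R)-4-(benzyloxy)-1-[(tert-butyldimethylsilyl)oxy]-3,8-dimethyl-3-[(triethylsilyl)oxy]-2,3-dihydroazulen-5(1H)-one
Conditions: TFA (5 equiv), CH2Cl2, 0 °C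
Reagents that add atoms: none
Why: Acid opens the cyclopropyl ketone at the internal C8–C10 bond to a tertiary allyl cation. Proton loss from C9 and 1,6-elimination of one benzyloxy group then give the tropone, the known rearrangement of σ-homo-o-benzoquinone monoacetals. The carbonyl remains on C7 and the ether on C6.

Step 15
Reactants: 22 (1R,3R)-4-(benzyloxy)-1-[(tert-butyldimethylsilyl)oxy]-3,8-dimethyl-3-[(triethylsilyl)oxy]-2,3-dihydroazulen-5(1H)-one
Product: 23 5-4-5 dienone: C7 ketone; C8=C9; C1=C5; 6β-benzyloxy; 10β-methyl; 2α-OTBS; 4β-OTES; 4α-methyl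
Conditions: hν (365 nm LED, Pyrex), degassed MeCN (5 mM), 10 °C, flow cell
Reagents that add atoms: none
Why: Excitation of the tropone π,π* state polarises the ring, and the C6=C5–C1=C10 diene closes by a disrotatory 4π electrocyclisation that forms C6–C10. The closest known reaction type is the photoisomerisation of 2-alkoxytropones to 1-alkoxybicyclo[3.2.0]hepta-3,6-dien-2-ones, which also operates in ring-fused tropolone ethers of the lumicolchicine type, where the ring-fusion carbons likewise end as the cyclobutene double bond. The one new bond divides the seven-membered ring into the cyclobutene (C1, C5, C6, C10; 4π disrotatory closure) and the cyclopentenone ring C (C6 to C10), closed by the same event. Disrotation within a seven-membered ring can only turn C7 and C9 to one face and the benzyloxy group and C14 to the other, so C6 and C10 are cis to each other by geometry. Their absolute sense comes from ring A: allylic 1,3-strain with C14 holds the C2 silyloxy group perpendicular on the α face, so C14 can leave the plane only towards β, and at the other peri contact the benzyloxy oxygen moves towards the C4 oxygen, which is effectively smaller than the α methyl C15. The step needs mode selectivity for C6–C10 over C8–C1; the alkoxy-bearing carbon is the preferred terminus in tropolone ethers, and the other mode would make C1 common to three rings. It also needs the product to survive, which 365 nm light and a short residence time secure, because only the tropone absorbs strongly there and secondary rearrangement or hydrogen abstraction from the benzyl CH2 is limited.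

Step 16
Reactants: 23 5-4-5 dienone
Product: 24 cyclobutene ketol: C7 ketone; C1=C5; 6β-hydroxy; other groups as in 23
Conditions: H2 (1 atm), Pd/C, EtOAc, rt
Reagents that add atoms: none
Why: Heterogeneous hydrogenation saturates the enone C8=C9 and cleaves the benzyl ether. The tetrasubstituted, fully flanked cyclobutene should adsorb too poorly to react, and any reduction would come from the same β face as in step 17.

Step 17
Reactants: 24 cyclobutene ketol
Product: 25 cis-syn-cis ketol: 1βH; 5βH; 6β-hydroxy; C7 ketone; 2α-OTBS; 4β-OTES
Conditions: [Ir(cod)(PCy3)(py)]PF6 (cat.), H2 (50 bar), CH2Cl2, rt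
Reagents that add atoms: none
Why: Hydroxyl-directed homogeneous hydrogenation, a reaction type that reaches tetrasubstituted alkenes. The allylic C6 hydroxyl binds iridium on the β face, and the α silyloxy group and ring C block the other, so H1 and H5 are delivered β and ring A folds syn to ring C.

Step 18
Reactants: 25 cis-syn-cis ketol
Product: 26 C7–C8 trimethylsilyl enol ether of 25 with 6β-OTMS
Conditions: TMSCl, LiHMDS (in-situ quench), THF, −78 to 0 °C
Reagents that add atoms: trimethylsilyl chloride, C[Si](C)(C)Cl
Why: C6 is quaternary, so only C8 can be deprotonated. The internal quench silylates the C6 alkoxide before it can start an α-ketol shift.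

Step 19
Reactants: 26 C7–C8 trimethylsilyl enol ether
Product: 28 6β,8β-dihydroxy C7 ketone, via bis(trimethylsilyl) ether 27 (not isolated)
Conditions: mCPBA, NaHCO3, CH2Cl2, −20 °C; then citric acid, MeOH, 0 °C
Reagents that add atoms: 3-chloroperbenzoic acid, OOC(=O)c1cccc(Cl)c1
Why: Rubottom oxidation. The α face of ring C lies inside the fold and is closed by ring A and its 2α substituent, so the enol ether is epoxidised from β, which sets C8. Mild acid removes only the TMS groups.

Step 20
Reactants: 28 6β,8β-dihydroxy C7 ketone; 29 (E)-2-methylbut-2-enoyl chloride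
Product: 30 8β-tigloyloxy 6β-hydroxy C7 ketone
Conditions: pyridine, DMAP (cat.), CH2Cl2, 0 °C
Reagents that add atoms: none
Why: Acylation discriminates the secondary C8 alcohol from the tertiary C6 alcohol. The E enoate is the stable isomer and cannot scramble.

Step 21
Reactants: 31 tert-butyl 2-(diethoxyphosphoryl)acetate
Product: 32 tert-butyl 2-(diethoxyphosphoryl)-3-hydroxypropanoate
Conditions: (CH2O)n, piperidine (cat.), MeOH, reflux
Reagents that add atoms: formaldehyde (as paraformaldehyde), C=O
Why: Amine-catalysed hydroxymethylation of a phosphonoacetate, the known first stage of phosphonoacrylate preparation; it brings in C13.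

Step 22
Reactants: 32 tert-butyl 2-(diethoxyphosphoryl)-3-hydroxypropanoate
Product: 33 tert-butyl 3-[(tert-butyldiphenylsilyl)oxy]-2-(diethoxyphosphoryl)propanoate
Conditions: TBDPSCl, imidazole, DMF, rt
Reagents that add atoms: tert-butyldiphenylsilyl chloride, CC(C)(C)[Si](Cl)(c1ccccc1)c1ccccc1
Why: Routine silylation of a primary alcohol; the acid-stable group survives step 23, and silanolate is a poor leaving group in step 25.

Step 23
Reactants: 33 tert-butyl 3-[(tert-butyldiphenylsilyl)oxy]-2-(diethoxyphosphoryl)propanoate
Product: 34 3-[(tert-butyldiphenylsilyl)oxy]-2-(diethoxyphosphoryl)propanoic acid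
Conditions: TFA, CH2Cl2, 0 °C to rt
Reagents that add atoms: none
Why: Acidolysis of a tert-butyl ester; no base is present, so β-elimination cannot occur.

Step 24
Reactants: 30 8β-tigloyloxy 6β-hydroxy C7 ketone; 34 3-[(tert-butyldiphenylsilyl)oxy]-2-(diethoxyphosphoryl)propanoic acid
Product: 35 C6 phosphonoacyl ester of 30
Conditions: DCC, DMAP, CH2Cl2, rt
Reagents that add atoms: none
Why: Steglich esterification. Activated phosphonoacetic acids acylate through a ketene-like species that reaches tertiary alcohols, and the tied-back cyclobutanol is less shielded than an open tertiary carbinol. C4–OH is masked.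

Step 25
Reactants: 35 C6 phosphonoacyl ester of 30
Product: 36 butenolide with C13 OTBDPS; 8β-tigloyloxy; 2α-OTBS; 4β-OTES
Conditions: LiCl, DBU, MeCN, 0 °C
Reagents that add atoms: none
Why: Intramolecular Horner–Wadsworth–Emmons reaction under Masamune–Roush conditions, the standard butenolide annulation of α-acyloxy ketones. Five-ring closure onto C7 outruns side reactions of the soft lithium phosphonate.

Step 26
Reactants: 36 butenolide
Product: 37 triol: 2α-OH; 4β-OH; C13 OH; 8β-tigloyloxy
Conditions: HF·pyridine, pyridine, THF, 0 °C to rt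
Reagents that add atoms: none
Why: Buffered fluoride removes all three silyl ethers without base, so neither C8 deprotonation nor ester cleavage can occur.

Step 27
Reactants: 37 triol
Product: 38 target CNP0210373.1
Conditions: AcOH, PPh3, DIAD, toluene, 0 °C to rt
Reagents that add atoms: acetic acid, CC(=O)O
Why: Double Mitsunobu esterification. The primary allylic C13 alcohol is acetylated directly (SN2′ would have to attack quaternary C7). The C2 alcohol is displaced with inversion by acetate from the open β face, which sets the final C2 configuration, and the tertiary C4 alcohol does not react.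

## Compound list

1 | 4-methylphenol | Cc1ccc(O)cc1 | starting material
2 | 3-chloropropanoyl chloride | ClCCC(Cl)=O | starting material
3 | 4-methylphenyl 3-chloropropanoate | Cc1ccc(OC(=O)CCCl)cc1 | intermediate
4 | 3-chloro-1-(2-hydroxy-5-methylphenyl)propan-1-one (Fries ketone, not isolated) | Cc1ccc(O)c(C(=O)CCCl)c1 | intermediate
5 | 7-hydroxy-4-methylindan-1-one | O=C1CCc2c(C)ccc(O)c21 | intermediate
6 | 6-bromo-7-hydroxy-4-methylindan-1-one | O=C1CCc2c(C)cc(Br)c(O)c21 | intermediate
7 | benzyl bromide | BrCc1ccccc1 | starting material
8 | 7-(benzyloxy)-6-bromo-4-methylindan-1-one | O=C1CCc2c(C)cc(Br)c(OCc3ccccc3)c21 | intermediate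
9 | lithium enolate of 8 (not isolated) | [Li]OC1=CCc2c(C)cc(Br)c(OCc3ccccc3)c21 | intermediate
10 | 7-(benzyloxy)-6-bromo-4-methyl-1H-inden-1-one | O=C1C=Cc2c(C)cc(Br)c(OCc3ccccc3)c21 | intermediate
11 | (3R)-7-(benzyloxy)-6-bromo-4-methyl-3-(4,4,5,5-tetramethyl-1,3,2-dioxaborolan-2-yl)indan-1-one (not isolated) | O=C1C[C@@H](B2OC(C)(C)C(C)(C)O2)c2c(C)cc(Br)c(OCc3ccccc3)c21 | intermediate
12 | (3R)-7-(benzyloxy)-6-bromo-3-hydroxy-4-methylindan-1-one | O=C1C[C@@H](O)c2c(C)cc(Br)c(OCc3ccccc3)c21 | intermediate
13 | (3R)-7-(benzyloxy)-6-bromo-3-[(tert-butyldimethylsilyl)oxy]-4-methylindan-1-one | O=C1C[C@@H](O[Si](C)(C)C(C)(C)C)c2c(C)cc(Br)c(OCc3ccccc3)c21 | intermediate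
14 | (3R)-7-(benzyloxy)-6-bromo-3-[(tert-butyldimethylsilyl)oxy]-4-methyl-1-methyleneindane | C=C1C[C@@H](O[Si](C)(C)C(C)(C)C)c2c(C)cc(Br)c(OCc3ccccc3)c21 | intermediate
15 | (1R,3R)-7-(benzyloxy)-6-bromo-3-[(tert-butyldimethylsilyl)oxy]-1,4-dimethylindan-1-ol | C[C@@]1(O)C[C@@H](O[Si](C)(C)C(C)(C)C)c2c(C)cc(Br)c(OCc3ccccc3)c21 | intermediate
16 | triethylsilyl ether of 15 | C[C@@]1(O[Si](CC)(CC)CC)C[C@@H](O[Si](C)(C)C(C)(C)C)c2c(C)cc(Br)c(OCc3ccccc3)c21 | intermediate
17 | aryllithium from 16 (not isolated) | C[C@@]1(O[Si](CC)(CC)CC)C[C@@H](O[Si](C)(C)C(C)(C)C)c2c(C)cc([Li])c(OCc3ccccc3)c21 | intermediate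
18 | dimethyl arylboronate from 17 (not isolated) | C[C@@]1(O[Si](CC)(CC)CC)C[C@@H](O[Si](C)(C)C(C)(C)C)c2c(C)cc(B(OC)OC)c(OCc3ccccc3)c21 | intermediate
19 | (1R,3R)-4-(benzyloxy)-1-[(tert-butyldimethylsilyl)oxy]-3,7-dimethyl-3-[(triethylsilyl)oxy]indan-5-ol | C[C@@]1(O[Si](CC)(CC)CC)C[C@@H](O[Si](C)(C)C(C)(C)C)c2c(C)cc(O)c(OCc3ccccc3)c21 | intermediate
20 | (1R,3R)-7,7-bis(benzyloxy)-3-[(tert-butyldimethylsilyl)oxy]-1,4-dimethyl-1-[(triethylsilyl)oxy]-1,2,3,7-tetrahydro-6H-inden-6-one | O=C1C=C(C)C2=C([C@](C)(O[Si](CC)(CC)CC)C[C@H]2O[Si](C)(C)C(C)(C)C)C1(OCc1ccccc1)OCc1ccccc1 | intermediate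
21 | cyclopropane adduct of 20 across C8=C10, C9 methylene β | O=C1[C@H]2C[C@@]2(C)C3=C([C@](C)(O[Si](CC)(CC)CC)C[C@H]3O[Si](C)(C)C(C)(C)C)C1(OCc1ccccc1)OCc1ccccc1 | intermediate
22 | (1R,3R)-4-(benzyloxy)-1-[(tert-butyldimethylsilyl)oxy]-3,8-dimethyl-3-[(triethylsilyl)oxy]-2,3-dihydroazulen-5(1H)-one (key-step precursor) | O=C1C=CC(C)=C2[C@H](O[Si](C)(C)C(C)(C)C)C[C@@](C)(O[Si](CC)(CC)CC)C2=C1OCc1ccccc1 | intermediate
23 | 5-4-5 dienone, 6β-OBn, 10β-Me, 2α-OTBS, 4β-OTES, C7=O, C8=C9, C1=C5 (key-step product) | O=C1C=C[C@]2(C)C3=C([C@](C)(O[Si](CC)(CC)CC)C[C@H]3O[Si](C)(C)C(C)(C)C)[C@]12OCc1ccccc1 | intermediate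
24 | cyclobutene ketol, 6β-OH, C7=O, C1=C5 | O=C1CC[C@]2(C)C3=C([C@](C)(O[Si](CC)(CC)CC)C[C@H]3O[Si](C)(C)C(C)(C)C)[C@]12O | intermediate
25 | cis-syn-cis ketol, 1βH, 5βH, 6β-OH, C7=O | O=C1CC[C@]2(C)[C@@H]3[C@H](O[Si](C)(C)C(C)(C)C)C[C@@](C)(O[Si](CC)(CC)CC)[C@@H]3[C@]12O | intermediate
26 | C7–C8 TMS enol ether, 6β-OTMS | C[Si](C)(C)OC1=CC[C@]2(C)[C@@H]3[C@H](O[Si](C)(C)C(C)(C)C)C[C@@](C)(O[Si](CC)(CC)CC)[C@@H]3[C@]12O[Si](C)(C)C | intermediate
27 | 6β,8β-bis(trimethylsilyloxy) C7 ketone (not isolated) | O=C1[C@@H](O[Si](C)(C)C)C[C@]2(C)[C@@H]3[C@H](O[Si](C)(C)C(C)(C)C)C[C@@](C)(O[Si](CC)(CC)CC)[C@@H]3[C@]12O[Si](C)(C)C | intermediate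
28 | 6β,8β-dihydroxy C7 ketone | O=C1[C@@H](O)C[C@]2(C)[C@@H]3[C@H](O[Si](C)(C)C(C)(C)C)C[C@@](C)(O[Si](CC)(CC)CC)[C@@H]3[C@]12O | intermediate
29 | (E)-2-methylbut-2-enoyl chloride (tigloyl chloride) | C/C=C(\C)C(Cl)=O | starting material
30 | 8β-tigloyloxy 6β-hydroxy C7 ketone | C/C=C(\C)C(=O)O[C@H]1C[C@]2(C)[C@@H]3[C@H](O[Si](C)(C)C(C)(C)C)C[C@@](C)(O[Si](CC)(CC)CC)[C@@H]3[C@]2(O)C1=O | intermediate
31 | tert-butyl 2-(diethoxyphosphoryl)acetate | CCOP(=O)(CC(=O)OC(C)(C)C)OCC | starting material
32 | tert-butyl 2-(diethoxyphosphoryl)-3-hydroxypropanoate (racemic) | CCOP(=O)(OCC)C(CO)C(=O)OC(C)(C)C | intermediate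
33 | tert-butyl 3-[(tert-butyldiphenylsilyl)oxy]-2-(diethoxyphosphoryl)propanoate (racemic) | CCOP(=O)(OCC)C(CO[Si](c1ccccc1)(c1ccccc1)C(C)(C)C)C(=O)OC(C)(C)C | intermediate
34 | 3-[(tert-butyldiphenylsilyl)oxy]-2-(diethoxyphosphoryl)propanoic acid (racemic) | CCOP(=O)(OCC)C(CO[Si](c1ccccc1)(c1ccccc1)C(C)(C)C)C(=O)O | intermediate
35 | C6 phosphonoacyl ester of 30 (C11 epimers) | C/C=C(\C)C(=O)O[C@H]1C[C@]2(C)[C@@H]3[C@H](O[Si](C)(C)C(C)(C)C)C[C@@](C)(O[Si](CC)(CC)CC)[C@@H]3[C@]2(OC(=O)C(CO[Si](c3ccccc3)(c3ccccc3)C(C)(C)C)P(=O)(OCC)OCC)C1=O | intermediate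
36 | protected butenolide, C13 OTBDPS | C/C=C(\C)C(=O)O[C@H]1C[C@]2(C)[C@@H]3[C@H](O[Si](C)(C)C(C)(C)C)C[C@@](C)(O[Si](CC)(CC)CC)[C@@H]3[C@@]23OC(=O)C(CO[Si](c4ccccc4)(c4ccccc4)C(C)(C)C)=C13 | intermediate
37 | triol, 2α-OH, 4β-OH, C13 OH | C/C=C(\C)C(=O)O[C@H]1C[C@]2(C)[C@@H]3[C@H](O)C[C@@](C)(O)[C@@H]3[C@@]23OC(=O)C(CO)=C13 | intermediate
38 | CNP0210373.1, (1R,2S,4R,5R,6R,8S,10R) in the locants used here | C/C=C(\C)C(=O)O[C@H]1C[C@]2(C)[C@@H]3[C@@H](OC(C)=O)C[C@@](C)(O)[C@@H]3[C@@]23OC(=O)C(COC(C)=O)=C13 | target

## Step count and least certain steps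

Total steps: 27. Longest linear sequence: 24 (steps 1–20 and 24–27). Steps 21–23 form the side branch.

**Step 15 (key step).**
- *Risk:* The most likely failures are an insufficient facial bias of the disrotation and a sluggish closure, because both termini are fully substituted and crowded by ring A. Over-irradiation and hydrogen abstraction from the benzylic CH2 are secondary losses.
- *Fallback:* The peri contact at C4/C6 is changed from a steric to a hydrogen-bond element. Starting from 22, the tertiary TES ether is removed selectively (PPTS, MeOH) to give the hydroxy tropone F1. Its β hydroxyl is small and can hold the benzyloxy oxygen on its own face. Irradiation as in step 15 should give the hydroxy photoproduct F2, and TESOTf with 2,6-lutidine returns to the route at 23.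

**Step 6.**
- *Risk:* Erosion of enantioselectivity at a β carbon crowded by the peri methyl, or oligomerisation of the reactive indenone before borylation.
- *Fallback:* Asymmetric catalysis is replaced by biocatalytic resolution, known for 3-hydroxyindanones. Starting from 10, borylation and oxidation with an achiral ligand (CuCl, DPEphos) give the racemic alcohol F3. A lipase with vinyl acetate acylates the R enantiomer to the acetate F4 and leaves the S alcohol F5. Enzymatic hydrolysis of F4 in buffer returns to the route at 12. F5 is dehydrated with catalytic TsOH back to 10 and recycled.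

**Step 14.**
- *Risk:* Protodesilylation of the TES ether, ionisation or a methyl shift at C4 next to the allyl cation, and, one step earlier, incomplete formation of the very crowded dibenzyl acetal.
- *Fallback:* The leaving group is changed so that strong acid is no longer needed. Starting from 19, Wessely-type oxidation with Pb(OAc)4 in CH2Cl2 gives the acetoxy benzyloxy dienone F6. Corey–Chaykovsky cyclopropanation gives the acetoxy cyclopropane F7. The acetate alone ionises with BF3·OEt2 and 2,6-di-tert-butylpyridine at −78 °C, which returns to the route at 22.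

**Step 17.**
- *Risk:* No turnover, because the alkene is tetrasubstituted and flanked by four substituted carbons, the 4β silyl ether crowds the iridium bound to O6, and the catalyst decays in the meantime.
- *Fallback:* The directing group and the order of events are changed. Starting from 23, PPTS in MeOH gives F2 (defined above). Its unhindered allylic C4 hydroxyl directs [Ir(cod)(PCy3)(py)]PF6 and H2 to the β face while the benzyl ether stays in place, giving the saturated hydroxy benzyl ether F8. TESOTf gives its silyl ether F9, and H2 over Pd/C returns to the route at 25.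

**Step 25 (with the acylation of step 24).**
- *Risk:* Slow esterification of the tertiary ketol by an α-branched acid, retro-oxa-Michael loss of silanolate from the phosphonate anion, and epimerisation at C8 under base.
- *Fallback:* C13 is attached after ring closure. Starting from 30, the smaller bromo(diethoxyphosphoryl)acetic acid (DCC, DMAP) gives the bromophosphonate ester F10. LiCl and DBU give the α-bromobutenolide F11. Stille coupling with (tributylstannyl)methanol and Pd(PPh3)4 gives the hydroxymethyl butenolide F12. HF·pyridine as in step 26 returns to the route at 37.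

**Step 27.**
- *Risk:* Failure to activate the C2 alcohol, which points into the fold, or anti elimination towards C3 in place of substitution.
- *Fallback:* The two acetates are separated, and the redox condensation is replaced by a sulfonate displacement. Starting from 37, Ac2O and pyridine at 0 °C acetylate only the primary alcohol to give the monoacetate F13. Tf2O and pyridine at −20 °C give the C2 triflate F14. CsOAc with 18-crown-6 in toluene displaces it from the β face and arrives at 38.

## Further compounds

F1 | step 15 | hydroxy tropone, 4β-OH analogue of 22 | O=C1C=CC(C)=C2[C@H](O[Si](C)(C)C(C)(C)C)C[C@@](C)(O)C2=C1OCc1ccccc1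
F2 | step 15 | hydroxy photoproduct, 4β-OH analogue of 23 | O=C1C=C[C@]2(C)C3=C([C@](C)(O)C[C@H]3O[Si](C)(C)C(C)(C)C)[C@]12OCc1ccccc1
F3 | step 6 | racemic 7-(benzyloxy)-6-bromo-3-hydroxy-4-methylindan-1-one | O=C1CC(O)c2c(C)cc(Br)c(OCc3ccccc3)c21
F4 | step 6 | (3R)-3-acetoxy-7-(benzyloxy)-6-bromo-4-methylindan-1-one | O=C1C[C@@H](OC(C)=O)c2c(C)cc(Br)c(OCc3ccccc3)c21
F5 | step 6 | (3S)-7-(benzyloxy)-6-bromo-3-hydroxy-4-methylindan-1-one | O=C1C[C@H](O)c2c(C)cc(Br)c(OCc3ccccc3)c21
F6 | step 14 | acetoxy benzyloxy dienone (C6 epimers) | O=C1C=C(C)C2=C([C@](C)(O[Si](CC)(CC)CC)C[C@H]2O[Si](C)(C)C(C)(C)C)C1(OC(C)=O)OCc1ccccc1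
F7 | step 14 | acetoxy cyclopropane (C6 epimers) | O=C1[C@H]2C[C@@]2(C)C3=C([C@](C)(O[Si](CC)(CC)CC)C[C@H]3O[Si](C)(C)C(C)(C)C)C1(OC(C)=O)OCc1ccccc1
F8 | step 17 | saturated hydroxy benzyl ether, 4β-OH, 6β-OBn | O=C1CC[C@]2(C)[C@@H]3[C@H](O[Si](C)(C)C(C)(C)C)C[C@@](C)(O)[C@@H]3[C@]12OCc1ccccc1
F9 | step 17 | triethylsilyl ether of F8 | O=C1CC[C@]2(C)[C@@H]3[C@H](O[Si](C)(C)C(C)(C)C)C[C@@](C)(O[Si](CC)(CC)CC)[C@@H]3[C@]12OCc1ccccc1
F10 | step 25 | bromophosphonate ester of 30 | C/C=C(\C)C(=O)O[C@H]1C[C@]2(C)[C@@H]3[C@H](O[Si](C)(C)C(C)(C)C)C[C@@](C)(O[Si](CC)(CC)CC)[C@@H]3[C@]2(OC(=O)C(Br)P(=O)(OCC)OCC)C1=O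
F11 | step 25 | α-bromobutenolide | C/C=C(\C)C(=O)O[C@H]1C[C@]2(C)[C@@H]3[C@H](O[Si](C)(C)C(C)(C)C)C[C@@](C)(O[Si](CC)(CC)CC)[C@@H]3[C@@]23OC(=O)C(Br)=C13
F12 | step 25 | hydroxymethyl butenolide | C/C=C(\C)C(=O)O[C@H]1C[C@]2(C)[C@@H]3[C@H](O[Si](C)(C)C(C)(C)C)C[C@@](C)(O[Si](CC)(CC)CC)[C@@H]3[C@@]23OC(=O)C(CO)=C13
F13 | step 27 | C13 monoacetate of 37 | C/C=C(\C)C(=O)O[C@H]1C[C@]2(C)[C@@H]3[C@H](O)C[C@@](C)(O)[C@@H]3[C@@]23OC(=O)C(COC(C)=O)=C13
F14 | step 27 | C2 triflate of F13 | C/C=C(\C)C(=O)O[C@H]1C[C@]2(C)[C@@H]3[C@H](OS(=O)(=O)C(F)(F)F)C[C@@](C)(O)[C@@H]3[C@@]23OC(=O)C(COC(C)=O)=C13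
A1 | alternative 1 | cyclobutane diazoketone with α C10–H | C[C@H]1[C@@H]2[C@@H](O[Si](C)(C)C(C)(C)C)C[C@@](C)(O[Si](CC)(CC)CC)[C@@H]2[C@]1(O[Si](CC)(CC)CC)[C@H](O[Si](C)(C)C(C)(C)C)C(=O)C=[N+]=[N-]
A2 | alternative 1 | cis-syn-cis tricycle with C8 ketone | O=C1C[C@]2(C)[C@@H]3[C@@H](O[Si](C)(C)C(C)(C)C)C[C@@](C)(O[Si](CC)(CC)CC)[C@@H]3[C@]2(O[Si](CC)(CC)CC)[C@@H]1O[Si](C)(C)C(C)(C)C
A3 | alternative 2 | cyclobutanone with tethered alkyne | CC(C)[Si](C(C)C)(C(C)C)O[C@H](C#CCOCc1ccc(OC)cc1)C[C@]2(C)[C@@H]3[C@@H](O[Si](C)(C)C(C)(C)C)C[C@@](C)(O[Si](C)(C)C)[C@@H]3C2=O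
A4 | alternative 2 | fully protected tetracycle | CC(C)[Si](C(C)C)(C(C)C)O[C@H]1C[C@]2(C)[C@@H]3[C@@H](O[Si](C)(C)C(C)(C)C)C[C@@](C)(O[Si](C)(C)C)[C@@H]3[C@@]23OC(=O)C(COCc4ccc(OC)cc4)=C13
A5 | alternative 3 | bicyclo[3.3.0]octane α-diazoketone | CC(C)(C)[Si](C)(C)O[C@H]1C[C@]2(C)C(=[N+]=[N-])C(=O)[C@H]([C@H](C)O)[C@]2(O[Si](CC)(CC)CC)C1(OC)OC
A6 | alternative 3 | ring-C-fused cyclobutane lactone | CC(C)(C)[Si](C)(C)O[C@H]1C[C@]2(C)[C@@H]3C(=O)O[C@@H](C)[C@@H]3[C@]2(O[Si](CC)(CC)CC)C1(OC)OC
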